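At late times links and first end groups fall in step, so the examination starts there.

| flask | first end groups | second end groups | scavenger | remark | time |
|---|---|---|---|---|---|
| Monday's | 0.050 M | 0.95 equiv | 0.30 equiv | run made earlier |  |
| Tuesday's | 0.050 M | 1.3 equiv | 0.30 equiv | run made earlier |  |
| Saturday's | 0.050 M | 2.1 equiv | 0.30 equiv | run made earlier |  |
| Wednesday's | 0.025 M | 0.95 equiv | 0.30 equiv | run made earlier |  |
| midnight | 0.050 M | 0.950 equiv (fed, over 10 d) | 0.300 equiv | all else is in the flask from the start; the feed brings no volume worth counting | 15 d |
| summer | 0.050 M (fed, over 10 d) | 0.950 equiv | 0.300 equiv | all else is in the flask from the start; the feed brings no volume worth counting | 15 d |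
| noon | 0.050 M | 0.950 equiv | 0.300 equiv | everything together at the start | 15 d |

| run | time / d | links / % | first end groups / % |
|---|---|---|---|
| Monday's | 4.00 | 37 | 17 |
| Monday's | 8.00 | 27 | 8 |
| Monday's | 12.0 | 26 | 5 |
| Monday's | 15.0 | 19 | 2 |
| Tuesday's | 2.50 | 53 | 12 |
| Tuesday's | 5.00 | 49 | 5 |
| Tuesday's | 6.00 | 47 | 4 |
| Tuesday's | 10.0 | 47 | 3 |
| Saturday's | 2.50 | 72 | 1 |
| Saturday's | 5.00 | 71 | 0 |
| Saturday's | 6.00 | 74 | 1 |
| Saturday's | 10.0 | 71 | 0 |
| Wednesday's | 0.625 | 25 | 69 |
| Wednesday's | 1.67 | 36 | 53 |
| Wednesday's | 4.00 | 31 | 38 |
| Wednesday's | 10.0 | 16 | 24 |

(standard deviation of a reading: 1.5 percentage points)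



* the best flask by amount of links, in percent of the first end groups charged; "all alike" if 1.5 percentage points covers them all (midnight / summer / noon / all alike)
* amount of links at the end, in percent of the first end groups charged, midnight
* amount of links at the end, in percent of the first end groups charged, summer
* amount of links at the end, in percent of the first end groups charged, noon

What do the late readings show? Between 8.00 d and 15.0 d, Monday's links drop 8 percentage points and its first end groups 6 points. Between 4.00 d and 10.0 d, Wednesday's drop 15 points and 14 points. Within the scatter that is one for one.

So what holds still? The link margin, c(links) minus c(first end groups) in percent of the charge 19 points. Monday's late readings average 19 points, and Wednesday's last two average −7.5 points.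

Where is its zero? The margin starts at minus the whole charge, and each first end group that couples raises it twice, once by leaving and once as a link. Zero is therefore the symmetric case: half coupled, and each link meets one first end group. Above zero links outlast first end groups; below it the reverse.

And the weak spot? Coupling per second end group charged reads 62.6% on Monday but 48.7% on Wednesday, less at the lower c(first end groups). So second end groups, the limiting reagent on Monday, are lost by a route that doesn't wait for a partner.

My verdict: summer makes them wait, so its margin falls far below zero and its links go towards nothing. Midnight I put below noon, with first end groups standing beside its links while the feed runs. Noon repeats Monday, about 19%, and is best.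

The forecast differs: summer best, with 24% for midnight, 45% for summer and 20% for noon, on the ground that “Summer keeps second groups in excess during most of the feed, so links survive best”.

The flasks give 15.7% for midnight, 0.437% for summer and 20.9% for noon, so noon is best.

    first end groups + second end groups → links + released group (k = 1.50 M⁻¹ h⁻¹)
    second end groups → decomposed reagent (k = 0.0265 h⁻¹)
    first end groups + links → side product (k = 0.454 M⁻¹ h⁻¹)
    second end groups + released group ⇌ idle adduct, settled at all times (K = 12.7 M⁻¹)
    scavenger + released group → scavenged by-product (k = 35.6 M⁻¹ h⁻¹)

Just after noon's start, coupling used second end groups 2.8 times as fast as decomposition did. By 15.0 d noon's margin was 17 points, against Monday's 19 points, and 17.3% links stood at 150 d. Summer's margin was −69 points, and at 150 d it held 68.7% first end groups and 0% links. The further flask, noon with 0.240 equiv of second end groups, ended on a margin of −66 points, holding 65.7% first end groups and 0.0753% links.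

(The readings stem from a simulated flask on assumed constants, noise included.)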